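**Retrosynthetic overview**

- The two halves differ at C8 (left: acetate axial, 8R; right: acetate equatorial, 8S) and at C3 (left acetate, right free alcohol), so the target is not a C2-symmetric dimer and is assembled from two different pieces.
- Key disconnection: the ring-to-chain bond C12–C9', not the central C11–C12 bond. A primary radical from the finished left half adds to (S)-4-acetoxy-2,4-dimethylcyclohexenone anti to the tertiary acetate, which sets C9' against C8'.
- The right oxepane is closed last on the coupled ketone, so the free C3' alcohol appears in the final step and needs no protecting group.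
- Left half: ring B from (S)-4-silyloxy-2-methylcyclohexenone; C9–C11 by radical conjugate addition of a succinate-derived radical; C10 by chiral-imine Michael addition; oxepane by ketalisation/reductive cleavage; C8 by methylcerium addition.
- Ring order: left ring B (bought carbocycle) → left oxepane → union → right ring B (preformed carbocycle) → right oxepane.

Assumption: locants follow the target as two C15 halves (left C1–C10 with the oxepane O between C4 and C5 and ring B = C5–C10; bridge C11–C12; right half primed), and (S)-4-hydroxycyclohex-2-en-1-one is bought as the single enantiomer.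

**Route**

Step 1
Reactants: 1 (S)-4-hydroxycyclohex-2-en-1-one
Product: 2 (S)-4-[(tert-butyldimethylsilyl)oxy]cyclohex-2-en-1-one
Conditions: TBSCl, imidazole, DMF, 0 °C → rt
Reagents that add atoms: tert-butyldimethylsilyl chloride, CC(C)(C)[Si](C)(C)Cl
Why: Imidazole-promoted silyl ether formation protects the future C8 oxygen and leaves the stereocentre untouched.

Step 2
Reactants: 2 (S)-4-[(tert-butyldimethylsilyl)oxy]cyclohex-2-en-1-one
Product: 3 (S)-4-[(tert-butyldimethylsilyl)oxy]-2-iodocyclohex-2-en-1-one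
Conditions: I2, pyridine/CH2Cl2, 0 °C → rt
Reagents that add atoms: iodine, II
Why: Johnson α-iodination of the enone (pyridine conjugate addition, iodination, elimination) gives the 2-iodoenone without affecting C8.

Step 3
Reactants: 3 (S)-4-[(tert-butyldimethylsilyl)oxy]-2-iodocyclohex-2-en-1-one
Product: 4 (S)-4-[(tert-butyldimethylsilyl)oxy]-2-methylcyclohex-2-en-1-one
Conditions: Me4Sn, PdCl2(PhCN)2 (5 mol%), AsPh3, CuI, NMP, 80 °C
Reagents that add atoms: tetramethylstannane, C[Sn](C)(C)C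
Why: Stille cross-coupling of the vinyl iodide installs the future C10 methyl group.

Step 4
Reactants: 5 succinic anhydride
Product: 7 benzyl (1,3-dioxoisoindolin-2-yl) succinate, via monobenzyl succinate 6 (not isolated)
Conditions: BnOH, DMAP (cat.), Et3N, CH2Cl2, rt; then N-hydroxyphthalimide, DIC, rt
Reagents that add atoms: benzyl alcohol, OCc1ccccc1; N-hydroxyphthalimide, O=C1c2ccccc2C(=O)N1O
Why: Anhydride ring-opening by the alcohol followed by carbodiimide (Steglich-type) esterification gives the redox-active N-acyloxyphthalimide.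

Step 5
Reactants: 4 (S)-4-[(tert-butyldimethylsilyl)oxy]-2-methylcyclohex-2-en-1-one; 7 benzyl (1,3-dioxoisoindolin-2-yl) succinate
Product: 8 benzyl 3-[(1S,2S,6S)-6-[(tert-butyldimethylsilyl)oxy]-2-methyl-3-oxocyclohexyl]propanoate
Conditions: Ru(bpy)3(PF6)2 (1 mol%), Hantzsch ester (1.5 equiv), 4 (1.5 equiv), DMF, blue LEDs, rt
Reagents that add atoms: none
Why: In this photoredox decarboxylative Giese reaction the primary radical released from the N-acyloxyphthalimide adds to the β-carbon C9 anti to the pseudo-axial silyloxy group, so the new C9 centre is trans to OTBS, while the C10 methine stays epimerisable (drawn as the trans isomer).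

Step 6
Reactants: 9 3-hydroxy-3-methylbutan-2-one; 10 paraformaldehyde (formaldehyde)
Product: 11 4-hydroxy-4-methylpent-1-en-3-one
Conditions: (CH2O)n, i-Pr2NH·CF3CO2H, CF3CO2H (cat.), THF, reflux
Reagents that add atoms: none
Why: Amine-salt-mediated α-methylenation of the methyl ketone (Mannich condensation then elimination) gives the vinyl ketone, which is used fresh.

Step 7
Reactants: 8 benzyl 3-[(1S,2S,6S)-6-[(tert-butyldimethylsilyl)oxy]-2-methyl-3-oxocyclohexyl]propanoate; 11 4-hydroxy-4-methylpent-1-en-3-one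
Product: 14 benzyl 3-[(1S,2S,6S)-6-[(tert-butyldimethylsilyl)oxy]-2-(4-hydroxy-4-methyl-3-oxopentyl)-2-methyl-3-oxocyclohexyl]propanoate, via ketimine 12 (not isolated), via Michael-adduct ketimine 13 (not isolated)
Conditions: (S)-1-phenylethylamine, TsOH (cat.), toluene, Dean–Stark; then 11, THF, 40 °C; then 10% aq. AcOH, rt
Reagents that add atoms: water, O
Why: In this d'Angelo chiral-imine Michael addition the secondary enamine tautomer reacts through its more substituted carbon on the face anti to the C9 side chain, the matched (S)-auxiliary reinforcing that face, so quaternary C10 forms with C1 trans to the C9 chain before hydrolysis returns the ketone.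

Step 8
Reactants: 14 benzyl 3-[(1S,2S,6S)-6-[(tert-butyldimethylsilyl)oxy]-2-(4-hydroxy-4-methyl-3-oxopentyl)-2-methyl-3-oxocyclohexyl]propanoate
Product: 15 benzyl 3-[(1S,2S,6S)-6-[(tert-butyldimethylsilyl)oxy]-2-[(3S)-3,4-dihydroxy-4-methylpentyl]-2-methyl-3-oxocyclohexyl]propanoate
Conditions: H2 (50 atm), RuCl2[(S)-BINAP] (1 mol%), EtOH, 40 °C
Reagents that add atoms: none
Why: Noyori hydroxyl-directed asymmetric hydrogenation reduces only the chelating α-hydroxy ketone (the unfunctionalised ring ketone is inert to this catalyst), and the (S)-ligand sets (3S) under reagent control.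

Step 9
Reactants: 15 benzyl 3-[(1S,2S,6S)-6-[(tert-butyldimethylsilyl)oxy]-2-[(3S)-3,4-dihydroxy-4-methylpentyl]-2-methyl-3-oxocyclohexyl]propanoate
Product: 17 benzyl 3-[(3S,5aS,6S,7S,9aS)-7-[(tert-butyldimethylsilyl)oxy]-3-hydroxy-2,2,5a-trimethyldecahydro-1-benzoxepin-6-yl]propanoate, via bicyclic ketal 16 (not isolated)
Conditions: TMSOTf, Et3SiH, CH2Cl2, −78 → −20 °C; aq. NaHCO3, then citric acid/MeOH
Reagents that add atoms: none
Why: Intramolecular ketalisation to a 6,8-dioxabicyclo[3.2.1]octane is followed by Et3SiH reductive cleavage (reductive etherification), in which the silyl Lewis acid ionises the less hindered C5–O3 bond and axial hydride delivery to the seven-membered oxocarbenium ion sets C5–H trans to the C10 methyl, giving the trans-fused oxepane and freeing the C3 alcohol.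

Step 10
Reactants: 17 benzyl 3-[(3S,5aS,6S,7S,9aS)-7-[(tert-butyldimethylsilyl)oxy]-3-hydroxy-2,2,5a-trimethyldecahydro-1-benzoxepin-6-yl]propanoate
Product: 18 benzyl 3-[(3S,5aS,6S,7S,9aS)-3-acetoxy-7-[(tert-butyldimethylsilyl)oxy]-2,2,5a-trimethyldecahydro-1-benzoxepin-6-yl]propanoate
Conditions: Ac2O, pyridine, DMAP (cat.), CH2Cl2, rt
Reagents that add atoms: acetic anhydride, CC(=O)OC(C)=O
Why: DMAP-catalysed acetylation of the only free alcohol installs the C3 acetate of the target.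

Step 11
Reactants: 18 benzyl 3-[(3S,5aS,6S,7S,9aS)-3-acetoxy-7-[(tert-butyldimethylsilyl)oxy]-2,2,5a-trimethyldecahydro-1-benzoxepin-6-yl]propanoate
Product: 19 benzyl 3-[(3S,5aS,6S,7S,9aS)-3-acetoxy-7-hydroxy-2,2,5a-trimethyldecahydro-1-benzoxepin-6-yl]propanoate
Conditions: HF·pyridine, THF/pyridine, 0 °C → rt
Reagents that add atoms: none
Why: Buffered fluoride desilylation removes the secondary silyl ether and leaves both esters intact.

Step 12
Reactants: 19 benzyl 3-[(3S,5aS,6S,7S,9aS)-3-acetoxy-7-hydroxy-2,2,5a-trimethyldecahydro-1-benzoxepin-6-yl]propanoate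
Product: 20 benzyl 3-[(3S,5aS,6S,9aS)-3-acetoxy-2,2,5a-trimethyl-7-oxodecahydro-1-benzoxepin-6-yl]propanoate
Conditions: Dess–Martin periodinane, NaHCO3, CH2Cl2, rt
Reagents that add atoms: none
Why: Dess–Martin oxidation gives the C8 ketone, and the adjacent C9 centre keeps its equatorial (thermodynamic) side chain.

Step 13
Reactants: 20 benzyl 3-[(3S,5aS,6S,9aS)-3-acetoxy-2,2,5a-trimethyl-7-oxodecahydro-1-benzoxepin-6-yl]propanoate
Product: 22 benzyl 3-[(3S,5aS,6S,7R,9aS)-3,7-diacetoxy-2,2,5a,7-tetramethyldecahydro-1-benzoxepin-6-yl]propanoate, via cerium alkoxide 21 (not isolated)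
Conditions: MeLi, CeCl3, THF, −78 °C; then Ac2O, DMAP, −78 °C → rt
Reagents that add atoms: methyllithium, [Li]C; acetic anhydride, CC(=O)OC(C)=O
Why: Organocerium 1,2-addition (Imamoto conditions) is selective for the ketone over the esters and comes from the equatorial direction away from the syn-axial C10 methyl, so the C8 oxygen ends up axial (8R), and in-situ acylation of the hindered alkoxide gives the tertiary acetate directly.

Step 14
Reactants: 22 benzyl 3-[(3S,5aS,6S,7R,9aS)-3,7-diacetoxy-2,2,5a,7-tetramethyldecahydro-1-benzoxepin-6-yl]propanoate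
Product: 24 1,3-dioxoisoindolin-2-yl 3-[(3S,5aS,6S,7R,9aS)-3,7-diacetoxy-2,2,5a,7-tetramethyldecahydro-1-benzoxepin-6-yl]propanoate, via carboxylic acid 23 (not isolated)
Conditions: H2 (1 atm), Pd/C, EtOAc, rt; filter; then N-hydroxyphthalimide, DIC, DMAP (cat.), CH2Cl2, rt
Reagents that add atoms: N-hydroxyphthalimide, O=C1c2ccccc2C(=O)N1O
Why: Benzyl ester hydrogenolysis followed by carbodiimide coupling converts the tail into the redox-active ester of the finished left half.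

Step 15
Reactants: 25 3-methylcyclohex-2-en-1-one
Product: 27 rac-1,3-dimethylcyclohex-2-en-1-yl acetate, via lithium alkoxide 26 (not isolated)
Conditions: MeLi, Et2O, −78 °C; then Ac2O, −78 → 0 °C
Reagents that add atoms: methyllithium, [Li]C; acetic anhydride, CC(=O)OC(C)=O
Why: 1,2-Addition of methyllithium to the enone and trapping of the tertiary allylic alkoxide gives the racemic acetate (allylic transposition is degenerate in this symmetrical allyl system).

Step 16
Reactants: 27 rac-1,3-dimethylcyclohex-2-en-1-yl acetate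
Product: 28 rac-1,3-dimethyl-4-oxocyclohex-2-en-1-yl acetate
Conditions: Rh2(cap)4 (cap = caprolactamate, 1 mol%), t-BuOOH (aq.), K2CO3, CH2Cl2, rt
Reagents that add atoms: tert-butyl hydroperoxide, CC(C)(C)OO
Why: Rh2(cap)4-catalysed allylic C–H oxidation (Doyle oxidation) converts the only allylic ring methylene into the enone carbonyl.

Step 17
Reactants: 28 rac-1,3-dimethyl-4-oxocyclohex-2-en-1-yl acetate
Product: 29 (S)-1,3-dimethyl-4-oxocyclohex-2-en-1-yl acetate
Conditions: preparative chiral SFC (amylose tris(3,5-dimethylphenylcarbamate) phase, CO2/i-PrOH)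
Reagents that add atoms: none
Why: Chromatographic resolution on a chiral stationary phase supplies the (S)-enantiomer, which carries the C8' configuration of the target.

Step 18
Reactants: 24 1,3-dioxoisoindolin-2-yl 3-[(3S,5aS,6S,7R,9aS)-3,7-diacetoxy-2,2,5a,7-tetramethyldecahydro-1-benzoxepin-6-yl]propanoate; 29 (S)-1,3-dimethyl-4-oxocyclohex-2-en-1-yl acetate
Product: 30 (3S,5aS,6S,7R,9aS)-6-{2-[(1S,2S,6S)-2-acetoxy-2,6-dimethyl-5-oxocyclohexyl]ethyl}-2,2,5a,7-tetramethyldecahydro-1-benzoxepine-3,7-diyl diacetate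
Conditions: Ru(bpy)3(PF6)2 (1 mol%), Hantzsch ester (1.5 equiv), 29 (3 equiv), DMF, blue LEDs, rt
Reagents that add atoms: none
Why: This photoredox decarboxylative Giese fragment coupling forms C12–C9' by addition of the primary left-half radical to the enone β-carbon anti to the pseudo-axial tertiary acetoxy group, which sets C9' trans to OAc and cis to the C8' methyl as in the target, while the C10' methine remains epimerisable.

Step 19
Reactants: 30 (3S,5aS,6S,7R,9aS)-6-{2-[(1S,2S,6S)-2-acetoxy-2,6-dimethyl-5-oxocyclohexyl]ethyl}-2,2,5a,7-tetramethyldecahydro-1-benzoxepine-3,7-diyl diacetate; 11 4-hydroxy-4-methylpent-1-en-3-one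
Product: 33 (3S,5aS,6S,7R,9aS)-6-{2-[(1S,2S,6S)-2-acetoxy-6-(4-hydroxy-4-methyl-3-oxopentyl)-2,6-dimethyl-5-oxocyclohexyl]ethyl}-2,2,5a,7-tetramethyldecahydro-1-benzoxepine-3,7-diyl diacetate, via ketimine 31 (not isolated), via Michael-adduct ketimine 32 (not isolated)
Conditions: (S)-1-phenylethylamine, 4 Å MS, TsOH (cat.), toluene, 40 °C; then 11, THF, 40 °C; then 10% aq. AcOH, rt
Reagents that add atoms: water, O
Why: The d'Angelo chiral-imine Michael addition on the only ketone attacks through the more substituted α-carbon on the face anti to the C9' chain and the C8' methyl (matched with the (S)-auxiliary), creating quaternary C10' with C1' trans to the chain.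

Step 20
Reactants: 33 (3S,5aS,6S,7R,9aS)-6-{2-[(1S,2S,6S)-2-acetoxy-6-(4-hydroxy-4-methyl-3-oxopentyl)-2,6-dimethyl-5-oxocyclohexyl]ethyl}-2,2,5a,7-tetramethyldecahydro-1-benzoxepine-3,7-diyl diacetate
Product: 34 (3S,5aS,6S,7R,9aS)-6-{2-[(1S,2S,6S)-2-acetoxy-6-[(3S)-3,4-dihydroxy-4-methylpentyl]-2,6-dimethyl-5-oxocyclohexyl]ethyl}-2,2,5a,7-tetramethyldecahydro-1-benzoxepine-3,7-diyl diacetate
Conditions: H2 (50 atm), RuCl2[(S)-BINAP] (1 mol%), EtOH, 40 °C
Reagents that add atoms: none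
Why: Noyori hydroxyl-directed hydrogenation of the α-hydroxy ketone sets (3'S) under ligand control and leaves the ring ketone and the three acetates alone.

Step 21
Reactants: 34 (3S,5aS,6S,7R,9aS)-6-{2-[(1S,2S,6S)-2-acetoxy-6-[(3S)-3,4-dihydroxy-4-methylpentyl]-2,6-dimethyl-5-oxocyclohexyl]ethyl}-2,2,5a,7-tetramethyldecahydro-1-benzoxepine-3,7-diyl diacetate
Product: 36 (3S,5aS,6S,7R,9aS)-6-{2-[(3S,5aS,6S,7S,9aS)-7-acetoxy-3-hydroxy-2,2,5a,7-tetramethyldecahydro-1-benzoxepin-6-yl]ethyl}-2,2,5a,7-tetramethyldecahydro-1-benzoxepine-3,7-diyl diacetate, via bicyclic ketal 35 (not isolated)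
Conditions: TMSOTf, Et3SiH, CH2Cl2, −78 °C; aq. NaHCO3, then citric acid/MeOH
Reagents that add atoms: none
Why: The ketalisation/reductive-etherification cascade of step 9, kept at −78 °C so the tertiary acetates survive, cleaves the C5'–O3' bond and delivers hydride axially to close the trans-fused right oxepane and release the free C3' alcohol of the target.

**Compound list**

1 | (S)-4-hydroxycyclohex-2-en-1-one | O=C1CC[C@H](O)C=C1 | starting material
2 | (S)-4-[(tert-butyldimethylsilyl)oxy]cyclohex-2-en-1-one | O=C1CC[C@H](O[Si](C)(C)C(C)(C)C)C=C1 | intermediate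
3 | (S)-4-[(tert-butyldimethylsilyl)oxy]-2-iodocyclohex-2-en-1-one | O=C1CC[C@H](O[Si](C)(C)C(C)(C)C)C=C1I | intermediate
4 | (S)-4-[(tert-butyldimethylsilyl)oxy]-2-methylcyclohex-2-en-1-one | O=C1CC[C@H](O[Si](C)(C)C(C)(C)C)C=C1C | intermediate
5 | succinic anhydride | O=C1CCC(=O)O1 | starting material
6 | monobenzyl succinate (4-(benzyloxy)-4-oxobutanoic acid) | OC(=O)CCC(=O)OCc1ccccc1 | intermediate
7 | benzyl (1,3-dioxoisoindolin-2-yl) succinate | O=C(CCC(=O)ON1C(=O)c2ccccc2C1=O)OCc1ccccc1 | intermediate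
8 | benzyl 3-[(1S,2S,6S)-6-[(tert-butyldimethylsilyl)oxy]-2-methyl-3-oxocyclohexyl]propanoate | O=C1CC[C@H](O[Si](C)(C)C(C)(C)C)[C@@H](CCC(=O)OCc2ccccc2)[C@@H]1C | intermediate
9 | 3-hydroxy-3-methylbutan-2-one | CC(=O)C(C)(C)O | starting material
10 | paraformaldehyde (formaldehyde) | C=O | starting material
11 | 4-hydroxy-4-methylpent-1-en-3-one | C=CC(=O)C(C)(C)O | intermediate
12 | (S)-1-phenylethyl ketimine of 8 | C[C@H](N=C1CC[C@H](O[Si](C)(C)C(C)(C)C)[C@@H](CCC(=O)OCc2ccccc2)[C@@H]1C)c1ccccc1 | intermediate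
13 | (S)-1-phenylethyl ketimine of 14 | C[C@H](N=C1CC[C@H](O[Si](C)(C)C(C)(C)C)[C@@H](CCC(=O)OCc2ccccc2)[C@]1(C)CCC(=O)C(C)(C)O)c1ccccc1 | intermediate
14 | benzyl 3-[(1S,2S,6S)-6-[(tert-butyldimethylsilyl)oxy]-2-(4-hydroxy-4-methyl-3-oxopentyl)-2-methyl-3-oxocyclohexyl]propanoate | O=C1CC[C@H](O[Si](C)(C)C(C)(C)C)[C@@H](CCC(=O)OCc2ccccc2)[C@]1(C)CCC(=O)C(C)(C)O | intermediate
15 | benzyl 3-[(1S,2S,6S)-6-[(tert-butyldimethylsilyl)oxy]-2-[(3S)-3,4-dihydroxy-4-methylpentyl]-2-methyl-3-oxocyclohexyl]propanoate | O=C1CC[C@H](O[Si](C)(C)C(C)(C)C)[C@@H](CCC(=O)OCc2ccccc2)[C@]1(C)CC[C@H](O)C(C)(C)O | intermediate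
16 | intramolecular ketal of 15 (C5 bridged to O3 and O4, 6,8-dioxabicyclo[3.2.1]octane core fused to ring B) | CC1(C)O[C@@]23CC[C@H](O[Si](C)(C)C(C)(C)C)[C@@H](CCC(=O)OCc4ccccc4)[C@]2(C)CC[C@@H]1O3 | intermediate
17 | benzyl 3-[(3S,5aS,6S,7S,9aS)-7-[(tert-butyldimethylsilyl)oxy]-3-hydroxy-2,2,5a-trimethyldecahydro-1-benzoxepin-6-yl]propanoate | O[C@H]1CC[C@]2(C)[C@H](CC[C@H](O[Si](C)(C)C(C)(C)C)[C@H]2CCC(=O)OCc3ccccc3)OC1(C)C | intermediate
18 | benzyl 3-[(3S,5aS,6S,7S,9aS)-3-acetoxy-7-[(tert-butyldimethylsilyl)oxy]-2,2,5a-trimethyldecahydro-1-benzoxepin-6-yl]propanoate | CC(=O)O[C@H]1CC[C@]2(C)[C@H](CC[C@H](O[Si](C)(C)C(C)(C)C)[C@H]2CCC(=O)OCc3ccccc3)OC1(C)C | intermediate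
19 | benzyl 3-[(3S,5aS,6S,7S,9aS)-3-acetoxy-7-hydroxy-2,2,5a-trimethyldecahydro-1-benzoxepin-6-yl]propanoate | CC(=O)O[C@H]1CC[C@]2(C)[C@H](CC[C@H](O)[C@H]2CCC(=O)OCc3ccccc3)OC1(C)C | intermediate
20 | benzyl 3-[(3S,5aS,6S,9aS)-3-acetoxy-2,2,5a-trimethyl-7-oxodecahydro-1-benzoxepin-6-yl]propanoate | CC(=O)O[C@H]1CC[C@]2(C)[C@H](CCC(=O)[C@H]2CCC(=O)OCc3ccccc3)OC1(C)C | intermediate
21 | dichlorocerium alkoxide of the C8 tertiary alcohol (methyl adduct of 20) | CC(=O)O[C@H]1CC[C@]2(C)[C@H](CC[C@@](C)([O-])[C@H]2CCC(=O)OCc3ccccc3)OC1(C)C.[Ce+3].[Cl-].[Cl-] | intermediate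
22 | benzyl 3-[(3S,5aS,6S,7R,9aS)-3,7-diacetoxy-2,2,5a,7-tetramethyldecahydro-1-benzoxepin-6-yl]propanoate | CC(=O)O[C@H]1CC[C@]2(C)[C@H](CC[C@@](C)(OC(C)=O)[C@H]2CCC(=O)OCc3ccccc3)OC1(C)C | intermediate
23 | 3-[(3S,5aS,6S,7R,9aS)-3,7-diacetoxy-2,2,5a,7-tetramethyldecahydro-1-benzoxepin-6-yl]propanoic acid | CC(=O)O[C@H]1CC[C@]2(C)[C@H](CC[C@@](C)(OC(C)=O)[C@H]2CCC(=O)O)OC1(C)C | intermediate
24 | 1,3-dioxoisoindolin-2-yl 3-[(3S,5aS,6S,7R,9aS)-3,7-diacetoxy-2,2,5a,7-tetramethyldecahydro-1-benzoxepin-6-yl]propanoate | CC(=O)O[C@H]1CC[C@]2(C)[C@H](CC[C@@](C)(OC(C)=O)[C@H]2CCC(=O)ON3C(=O)c4ccccc4C3=O)OC1(C)C | intermediate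
25 | 3-methylcyclohex-2-en-1-one | CC1=CC(=O)CCC1 | starting material
26 | lithium 1,3-dimethylcyclohex-2-en-1-olate | CC1=CC(C)([O-])CCC1.[Li+] | intermediate
27 | rac-1,3-dimethylcyclohex-2-en-1-yl acetate | CC1=CC(C)(OC(C)=O)CCC1 | intermediate
28 | rac-1,3-dimethyl-4-oxocyclohex-2-en-1-yl acetate | CC1=CC(C)(OC(C)=O)CCC1=O | intermediate
29 | (S)-1,3-dimethyl-4-oxocyclohex-2-en-1-yl acetate | CC1=C[C@@](C)(OC(C)=O)CCC1=O | intermediate
30 | (3S,5aS,6S,7R,9aS)-6-{2-[(1S,2S,6S)-2-acetoxy-2,6-dimethyl-5-oxocyclohexyl]ethyl}-2,2,5a,7-tetramethyldecahydro-1-benzoxepine-3,7-diyl diacetate | CC(=O)O[C@H]1CC[C@]2(C)[C@H](CC[C@@](C)(OC(C)=O)[C@H]2CC[C@H]3[C@H](C)C(=O)CC[C@]3(C)OC(C)=O)OC1(C)C | intermediate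
31 | (S)-1-phenylethyl ketimine of 30 | CC(=O)O[C@H]1CC[C@]2(C)[C@H](CC[C@@](C)(OC(C)=O)[C@H]2CC[C@H]3[C@H](C)C(=N[C@@H](C)c4ccccc4)CC[C@]3(C)OC(C)=O)OC1(C)C | intermediate
32 | (S)-1-phenylethyl ketimine of 33 | CC(=O)O[C@H]1CC[C@]2(C)[C@H](CC[C@@](C)(OC(C)=O)[C@H]2CC[C@H]3[C@](C)(CCC(=O)C(C)(C)O)C(=N[C@@H](C)c4ccccc4)CC[C@]3(C)OC(C)=O)OC1(C)C | intermediate
33 | (3S,5aS,6S,7R,9aS)-6-{2-[(1S,2S,6S)-2-acetoxy-6-(4-hydroxy-4-methyl-3-oxopentyl)-2,6-dimethyl-5-oxocyclohexyl]ethyl}-2,2,5a,7-tetramethyldecahydro-1-benzoxepine-3,7-diyl diacetate | CC(=O)O[C@H]1CC[C@]2(C)[C@H](CC[C@@](C)(OC(C)=O)[C@H]2CC[C@H]3[C@](C)(CCC(=O)C(C)(C)O)C(=O)CC[C@]3(C)OC(C)=O)OC1(C)C | intermediate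
34 | (3S,5aS,6S,7R,9aS)-6-{2-[(1S,2S,6S)-2-acetoxy-6-[(3S)-3,4-dihydroxy-4-methylpentyl]-2,6-dimethyl-5-oxocyclohexyl]ethyl}-2,2,5a,7-tetramethyldecahydro-1-benzoxepine-3,7-diyl diacetate | CC(=O)O[C@H]1CC[C@]2(C)[C@H](CC[C@@](C)(OC(C)=O)[C@H]2CC[C@H]3[C@](C)(CC[C@H](O)C(C)(C)O)C(=O)CC[C@]3(C)OC(C)=O)OC1(C)C | intermediate
35 | intramolecular ketal of 34 (C5' bridged to O3' and O4') | CC(=O)O[C@H]1CC[C@]2(C)[C@H](CC[C@@](C)(OC(C)=O)[C@H]2CC[C@H]3[C@]4(C)CC[C@@H]5O[C@@]4(CC[C@]3(C)OC(C)=O)OC5(C)C)OC1(C)C | intermediate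
36 | (3S,5aS,6S,7R,9aS)-6-{2-[(3S,5aS,6S,7S,9aS)-7-acetoxy-3-hydroxy-2,2,5a,7-tetramethyldecahydro-1-benzoxepin-6-yl]ethyl}-2,2,5a,7-tetramethyldecahydro-1-benzoxepine-3,7-diyl diacetate | CC(=O)O[C@H]1CC[C@]2(C)[C@H](CC[C@@](C)(OC(C)=O)[C@H]2CC[C@H]2[C@]3(C)CC[C@H](O)C(C)(C)O[C@H]3CC[C@]2(C)OC(C)=O)OC1(C)C | target

**Step count and risks**

Total steps: 21. Longest linear sequence: 16 (steps 1, 2, 3, 5, 7–14, 18–21).

Steps most likely to fail:

- Step 18 (fragment-coupling Giese reaction). The risks are premature reduction of the valuable primary radical and imperfect facial selectivity at C9'. Fallback: the acid 23 is converted by Suárez iododecarboxylation (PhI(OAc)2, I2, hν) into (3S,5aS,6S,7R,9aS)-6-(2-iodoethyl)-2,2,5a,7-tetramethyldecahydro-1-benzoxepine-3,7-diyl diacetate F1. The same C12 radical is then generated by iodine-atom abstraction in a silane chain ((Me3Si)3SiH, Et3B/air, excess 29), where no photoreductant competes for the radical. This sets out from 23 and returns to the route at 30.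

- Step 19 (quaternary C10' by chiral-imine Michael addition on the hindered late-stage ketone). Fallback: 30 is converted (Me3SiCl, NaI, Et3N, MeCN) into its thermodynamic trimethylsilyl enol ether F2, and 11 is silylated (Me3SiCl, imidazole) to 4-methyl-4-[(trimethylsilyl)oxy]pent-1-en-3-one F3. A Sc(OTf)3-catalysed Mukaiyama–Michael addition of F2 to F3 at −78 °C with aqueous fluoride work-up then gives the diketone. This sets out from 30 (and 11) and returns at 33.

- Step 21 (final ketalisation/reductive cleavage). The risks are opening of the ketal toward the tetrahydropyran and ionisation of the tertiary acetates. Fallback: the secondary C3' alcohol of 34 is silylated (Et3SiCl, imidazole) to the triethylsilyl ether F4, so only the tertiary C4' hydroxyl can engage the ketone. Direct reductive etherification (Bi(OTf)3, Et3SiH, MeCN, −40 °C) gives the oxepane triethylsilyl ether F5, and HF·pyridine removes the silyl group. This sets out from 34 and returns at 36.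

**Further compounds**

F1 | step 18 | (3S,5aS,6S,7R,9aS)-6-(2-iodoethyl)-2,2,5a,7-tetramethyldecahydro-1-benzoxepine-3,7-diyl diacetate | CC(=O)O[C@H]1CC[C@]2(C)[C@H](CC[C@@](C)(OC(C)=O)[C@H]2CCI)OC1(C)C
F2 | step 19 | trimethylsilyl enol ether of 30 (C5'(OSiMe3)=C10'(Me)) | CC(=O)O[C@H]1CC[C@]2(C)[C@H](CC[C@@](C)(OC(C)=O)[C@H]2CC[C@H]3C(C)=C(O[Si](C)(C)C)CC[C@]3(C)OC(C)=O)OC1(C)C
F3 | step 19 | 4-methyl-4-[(trimethylsilyl)oxy]pent-1-en-3-one | C=CC(=O)C(C)(C)O[Si](C)(C)C
F4 | step 21 | C3' triethylsilyl ether of 34 | CC(=O)O[C@H]1CC[C@]2(C)[C@H](CC[C@@](C)(OC(C)=O)[C@H]2CC[C@H]3[C@](C)(CC[C@H](O[Si](CC)(CC)CC)C(C)(C)O)C(=O)CC[C@]3(C)OC(C)=O)OC1(C)C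
F5 | step 21 | C3' triethylsilyl ether of 36 | CC(=O)O[C@H]1CC[C@]2(C)[C@H](CC[C@@](C)(OC(C)=O)[C@H]2CC[C@H]2[C@]3(C)CC[C@H](O[Si](CC)(CC)CC)C(C)(C)O[C@H]3CC[C@]2(C)OC(C)=O)OC1(C)C
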